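0.900 equivalents of partner per substrate: that is alpha, and the violet run beside it holds 1.29, at the same [substrate] of 17 mM. The [partner] values look close, 15.3 mM against 22 mM, but they lie on opposite sides of 17 mM.

| flask | substrate | partner | remark | time |
|---|---|---|---|---|
| violet | 17 mM | 22 mM | run made earlier |  |
| grey | 17 mM | 70 mM | run made earlier |  |
| theta | 17 mM | 50.0 mM |  | 100 h |
| alpha | 17 mM | 15.3 mM |  | 25 h |

- violet (time / h: target / %, substrate / %): 3.00: 17.2, 3.4; 6.00: 27.4, 0.6; 8.00: 32.4, 0; 12.0: 34.9, 0; 15.0: 37.7, 0.9; 20.0: 36.7, 0.7
- grey (time / h: target / %, substrate / %): 1.33: 10.3, 0; 3.00: 19.5, 0.8; 6.00: 31.0, 0; 10.0: 34.9, 0.8; 12.0: 35.4, 1.7; 20.0: 38.3, 0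

(standard deviation of a reading: 1 percentage point)

- the analysis behind the earlier runs scatters by 1 percentage point, standard deviation
- steps that have been proposed: substrate + partner -> intermediate; intermediate <-> target

- the winner by amount of target, in percent of the substrate charged; "neither" if no more than 2 percentage points parts them (theta / alpha / neither)
- how much target is there at the end, in percent of the substrate charged: theta
- how much target is there at the end, in percent of the substrate charged: alpha

I follow one substrate molecule through two forks. At the first it meets a partner or stays substrate; at the second, the intermediate it became ends as target or stays intermediate. In the violet run, [partner] exceeds [substrate] and substrate reads 0.7 % at 20.0 h, so nearly all of it has passed the first fork. Target then reads 36.7 % in the violet run and 38.3 % in the grey run at 20.0 h, a difference of 1.6 percentage points against a scatter of 1 point on each reading, although [partner] went from 22 mM to 70 mM. Their mean, 37.5 %, is my reading of the fork share: the part of the captured substrate that stands as target at the plateau.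

I therefore expect alpha and the violet run to part at the first fork. In alpha, partner is the limiting reagent, one partner captures one substrate, and my reckoning gives 33.8 %. Theta holds 2.94 equivalents, so I expect its capture to be complete and give it the fork share itself. Both times exceed 15.0 h, by which the violet target has stopped rising within the scatter. My gap of 3.7 points is larger than the margin of 2 points.

The forecast names theta, with 37.5 % for theta and 33.3 % for alpha, on this ground: “The plateau is the same at 22 and 70 mM partner”. Its alpha stands 0.45 points below mine, since it allows for a slow tail and relaxation.

The flask gives theta: 38.7 % for theta and 34.7 % for alpha, 4.0 points apart.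

    substrate + partner → intermediate (k = 2.59 M⁻¹ min⁻¹)
    intermediate ⇌ target (K = 0.632, k = 0.00147 min⁻¹)

At 25.0 h, alpha keeps 10.0 % of its substrate and 0.0136 % of its partner charge. The fork share times 0.900 lies 0.92 points under alpha's target. A neighbour of theta, the same but for a [substrate] of 68 mM, has 0.735 equiv of partner, so the fork share gives it 27.6 %, and that neighbour ends at 28.5 %.

All runs come from a simulation on assumed constants; scatter was added.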